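**Plan**
- Retrosynthesis: the ring B quinone is traced back to a 3'-hydroxy-4'-methoxyphenyl group (C6'=O removed). Ring C is then opened at C2–C3, the resulting aryl benzyl ether is cut at O1–CH2, and the diazo carbon is traced to the methyl of an acetophenone.
- Enabling feature: C2 of ring C is a benzylic carbon bonded to O1 and lies next to the C3 methylene, which is α to the C4 ketone. A carbenoid at C3 can therefore insert into one of the two enantiotopic benzylic C–H bonds of an O–CH2–aryl ether.
- Forward: ring A (from phloroacetophenone) and ring B (from isovanillin) are joined by etherification. Diazo transfer and carbenoid insertion then close ring C, and desilylation and oxidation of ring B finish the synthesis.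
- Stereochemistry: the only stereocentre, C2 (S), is set in the insertion by a chiral dirhodium carboxylate. The two steps that follow are kept non-basic so that C2 is not racemised through ring opening.

Key step: step 8

Remark (assumption): flavanone numbering is used (O1, C2–C4, ring A C5–C8, ring B primed). The route is written for the enantiomer of Rh2(PTTL)4 that favours the (S)-chromanone.

Step 1
Reactants: 1 isovanillin (3-hydroxy-4-methoxybenzaldehyde)
Product: 2 3-(tert-butyldimethylsilyloxy)-4-methoxybenzaldehyde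
Conditions: TBSCl, imidazole, DMF, rt
Reagents that add atoms: tert-butyldimethylsilyl chloride, CC(C)(C)[Si](C)(C)Cl
Why: Imidazole-promoted O-silylation of the single phenol is a standard protection that leaves the aldehyde untouched.

Step 2
Reactants: 2 3-(tert-butyldimethylsilyloxy)-4-methoxybenzaldehyde
Product: 3 [3-(tert-butyldimethylsilyloxy)-4-methoxyphenyl]methanol
Conditions: NaBH4, MeOH, 0 °C
Reagents that add atoms: none
Why: Borohydride reduction of the aldehyde gives the benzylic alcohol, and the aryl silyl ether is stable to NaBH4 in cold methanol.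

Step 3
Reactants: 4 phloroacetophenone (1-(2,4,6-trihydroxyphenyl)ethan-1-one)
Product: 5 1-(2,4,6-trihydroxy-3,5-dimethylphenyl)ethan-1-one
Conditions: MeI (2.1 equiv), NaOMe (2.1 equiv), MeOH, 0 °C → rt
Reagents that add atoms: iodomethane, CI
Why: Nuclear C-methylation of an acylphloroglucinol: in methanol the ambident phenoxide, its oxygens solvated by hydrogen bonding, reacts with MeI at the two free ring carbons and rearomatises after each alkylation, while the limited stoichiometry holds back geminal dimethylation.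

Step 4
Reactants: 5 1-(2,4,6-trihydroxy-3,5-dimethylphenyl)ethan-1-one
Product: 6 1-(2,6-dihydroxy-4-methoxy-3,5-dimethylphenyl)ethan-1-one
Conditions: Me2SO4 (1.0 equiv), K2CO3 (1.0 equiv), acetone, rt
Reagents that add atoms: dimethyl sulfate, COS(=O)(=O)OC
Why: Williamson O-methylation with one equivalent of electrophile goes to the hydroxyl para to the acetyl group, which is the most acidic and cannot chelate to the carbonyl.

Step 5
Reactants: 6 1-(2,6-dihydroxy-4-methoxy-3,5-dimethylphenyl)ethan-1-one; 3 [3-(tert-butyldimethylsilyloxy)-4-methoxyphenyl]methanol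
Product: 7 1-{2-[3-(tert-butyldimethylsilyloxy)-4-methoxybenzyloxy]-6-hydroxy-4-methoxy-3,5-dimethylphenyl}ethan-1-one
Conditions: PPh3, DIAD, THF, 0 °C → rt
Reagents that add atoms: none
Why: Mitsunobu etherification: the primary benzylic alcohol is activated as its alkoxyphosphonium ion and displaced by one of the two equivalent phenols of 6; the reaction should stop at the mono-ether because the remaining hydroxyl is then locked in a hydrogen bond to the ketone, and ring A has no free carbon for C-benzylation.

Step 6
Reactants: 7 1-{2-[3-(tert-butyldimethylsilyloxy)-4-methoxybenzyloxy]-6-hydroxy-4-methoxy-3,5-dimethylphenyl}ethan-1-one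
Product: 8 1-{2-[3-(tert-butyldimethylsilyloxy)-4-methoxybenzyloxy]-4-methoxy-3,5-dimethyl-6-(triisopropylsilyloxy)phenyl}ethan-1-one
Conditions: TIPSOTf, 2,6-lutidine, CH2Cl2, 0 °C
Reagents that add atoms: triisopropylsilyl trifluoromethanesulfonate, CC(C)[Si](C(C)C)(C(C)C)OS(=O)(=O)C(F)(F)F
Why: A silyl triflate with a hindered pyridine base silylates even a chelated, di-ortho-substituted phenol; the bulky triisopropylsilyl group is chosen because it resists transfer to the enolate in step 7 and makes its oxygen a poor ylide donor in step 8.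

Step 7
Reactants: 8 1-{2-[3-(tert-butyldimethylsilyloxy)-4-methoxybenzyloxy]-4-methoxy-3,5-dimethyl-6-(triisopropylsilyloxy)phenyl}ethan-1-one
Product: 10 2-diazo-1-{2-[3-(tert-butyldimethylsilyloxy)-4-methoxybenzyloxy]-4-methoxy-3,5-dimethyl-6-(triisopropylsilyloxy)phenyl}ethan-1-one, via trifluoroacetyl diketone 9 (not isolated)
Conditions: LiN(SiMe3)2, THF, −78 °C; CF3CO2CH2CF3; then MsN3, Et3N, H2O (1 equiv), MeCN, rt
Reagents that add atoms: methanesulfonyl azide, CS(=O)(=O)N=[N+]=[N-] (the two diazo nitrogens of 10); 2,2,2-trifluoroethyl trifluoroacetate, O=C(OCC(F)(F)F)C(F)(F)F (the trifluoroacetyl group of 9 only)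
Why: Detrifluoroacetylative (Regitz-type deacylative) diazo transfer: the kinetic lithium enolate of the methyl ketone is C-trifluoroacetylated to the activated 1,3-diketone 9, whose enolate adds to mesyl azide and fragments with loss of N-mesyl trifluoroacetamide to leave the terminal diazoketone.

Step 8
Reactants: 10 2-diazo-1-{2-[3-(tert-butyldimethylsilyloxy)-4-methoxybenzyloxy]-4-methoxy-3,5-dimethyl-6-(triisopropylsilyloxy)phenyl}ethan-1-one
Product: 11 (S)-2-[3-(tert-butyldimethylsilyloxy)-4-methoxyphenyl]-7-methoxy-6,8-dimethyl-5-(triisopropylsilyloxy)chroman-4-one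
Conditions: Rh2(PTTL)4 {dirhodium tetrakis[N-phthaloyl-tert-leucinate]} (2 mol %, the enantiomer that delivers (S)-11), CH2Cl2, 0 °C → rt, slow addition of 10 at high dilution
Reagents that add atoms: none
Why: The dirhodium carboxylate expels N2 from 10 to give an electrophilic rhodium carbenoid at the future C3, which inserts into a benzylic C–H bond of the ortho O–CH2–aryl group through a concerted, asynchronous three-centre transition state with hydride-like transfer, the developing positive charge being stabilised by the ether oxygen and the 4-methoxyaryl ring. The closest known reaction is the dirhodium-carboxylate-catalysed C–H insertion of 2-alkoxyaryl diazomethyl ketones to 2-substituted chroman-4-ones. Ring C closes as a six-membered ring by 1,6-insertion (carbenoid carbon, C4, C4a, C8a, O1, C2), the new bond being C2–C3. The C2 stereocentre is set by the catalyst, whose four N-phthaloyl-tert-leucinate ligands form a chiral pocket that tells the two enantiotopic benzylic hydrogens apart. Insertion must win over oxonium ylide formation with benzyl shift and over carbene dimerisation; a rhodium carboxylate instead of a copper catalyst, the weakly basic aryl ether oxygen conjugated to the ketone, and slow addition favour insertion. The fully substituted ring A offers no aromatic C–H or cycloaddition site, and the bulky silyl ether on the other ortho oxygen has no α-oxy C–H bond within reach.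

Step 9
Reactants: 11 (S)-2-[3-(tert-butyldimethylsilyloxy)-4-methoxyphenyl]-7-methoxy-6,8-dimethyl-5-(triisopropylsilyloxy)chroman-4-one
Product: 12 (S)-5-hydroxy-2-(3-hydroxy-4-methoxyphenyl)-7-methoxy-6,8-dimethylchroman-4-one
Conditions: Bu4NF/AcOH (1:1, 2.5 equiv), THF, 0 °C → rt
Reagents that add atoms: none
Why: Fluoride-mediated desilylation cleaves both aryl silyl ethers, and the acetic acid buffer keeps the medium non-basic so that the 5-hydroxyflavanone does not open to the chalcone by retro-oxa-Michael reaction and C2 keeps its configuration.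

Step 10
Reactants: 12 (S)-5-hydroxy-2-(3-hydroxy-4-methoxyphenyl)-7-methoxy-6,8-dimethylchroman-4-one
Product: 13 (S)-2-(5-hydroxy-7-methoxy-6,8-dimethyl-4-oxochroman-2-yl)-5-methoxycyclohexa-2,5-diene-1,4-dione
Conditions: (KSO3)2NO (2.5 equiv), KH2PO4 (aq, pH about 6), acetone–H2O, 0 °C → rt
Reagents that add atoms: potassium nitrosodisulfonate, [K+].[K+].[O]N(S(=O)(=O)[O-])S(=O)(=O)[O-] (the new carbonyl oxygen at C6')
Why: Teuber oxidation: the nitroxyl radical abstracts the hydrogen of the non-chelated ring B phenol and a second equivalent delivers oxygen to the free para carbon C6', giving the methoxy-para-quinone after loss of imidodisulfonate; the ring A phenol is hydrogen-bonded to the C4 ketone on a fully substituted ring and should not react, and the near-neutral buffer should leave C2 untouched.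

**Compound list**
1 | isovanillin (3-hydroxy-4-methoxybenzaldehyde) | COc1ccc(C=O)cc1O | starting material
2 | 3-(tert-butyldimethylsilyloxy)-4-methoxybenzaldehyde | COc1ccc(C=O)cc1O[Si](C)(C)C(C)(C)C | intermediate
3 | [3-(tert-butyldimethylsilyloxy)-4-methoxyphenyl]methanol | COc1ccc(CO)cc1O[Si](C)(C)C(C)(C)C | intermediate
4 | phloroacetophenone (1-(2,4,6-trihydroxyphenyl)ethan-1-one) | CC(=O)c1c(O)cc(O)cc1O | starting material
5 | 1-(2,4,6-trihydroxy-3,5-dimethylphenyl)ethan-1-one | CC(=O)c1c(O)c(C)c(O)c(C)c1O | intermediate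
6 | 1-(2,6-dihydroxy-4-methoxy-3,5-dimethylphenyl)ethan-1-one | CC(=O)c1c(O)c(C)c(OC)c(C)c1O | intermediate
7 | 1-{2-[3-(tert-butyldimethylsilyloxy)-4-methoxybenzyloxy]-6-hydroxy-4-methoxy-3,5-dimethylphenyl}ethan-1-one | CC(=O)c1c(O)c(C)c(OC)c(C)c1OCc1ccc(OC)c(O[Si](C)(C)C(C)(C)C)c1 | intermediate
8 | 1-{2-[3-(tert-butyldimethylsilyloxy)-4-methoxybenzyloxy]-4-methoxy-3,5-dimethyl-6-(triisopropylsilyloxy)phenyl}ethan-1-one | CC(=O)c1c(O[Si](C(C)C)(C(C)C)C(C)C)c(C)c(OC)c(C)c1OCc1ccc(OC)c(O[Si](C)(C)C(C)(C)C)c1 | intermediate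
9 | 4,4,4-trifluoro-1-{2-[3-(tert-butyldimethylsilyloxy)-4-methoxybenzyloxy]-4-methoxy-3,5-dimethyl-6-(triisopropylsilyloxy)phenyl}butane-1,3-dione | O=C(CC(=O)C(F)(F)F)c1c(O[Si](C(C)C)(C(C)C)C(C)C)c(C)c(OC)c(C)c1OCc1ccc(OC)c(O[Si](C)(C)C(C)(C)C)c1 | intermediate (not isolated)
10 | 2-diazo-1-{2-[3-(tert-butyldimethylsilyloxy)-4-methoxybenzyloxy]-4-methoxy-3,5-dimethyl-6-(triisopropylsilyloxy)phenyl}ethan-1-one | [N-]=[N+]=CC(=O)c1c(O[Si](C(C)C)(C(C)C)C(C)C)c(C)c(OC)c(C)c1OCc1ccc(OC)c(O[Si](C)(C)C(C)(C)C)c1 | intermediate
11 | (S)-2-[3-(tert-butyldimethylsilyloxy)-4-methoxyphenyl]-7-methoxy-6,8-dimethyl-5-(triisopropylsilyloxy)chroman-4-one | COc1ccc(cc1O[Si](C)(C)C(C)(C)C)[C@@H]2CC(=O)c3c(O[Si](C(C)C)(C(C)C)C(C)C)c(C)c(OC)c(C)c3O2 | intermediate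
12 | (S)-5-hydroxy-2-(3-hydroxy-4-methoxyphenyl)-7-methoxy-6,8-dimethylchroman-4-one | COc1ccc(cc1O)[C@@H]2CC(=O)c3c(O)c(C)c(OC)c(C)c3O2 | intermediate
13 | (S)-2-(5-hydroxy-7-methoxy-6,8-dimethyl-4-oxochroman-2-yl)-5-methoxycyclohexa-2,5-diene-1,4-dione | COC1=CC(=O)C([C@@H]2CC(=O)c3c(O)c(C)c(OC)c(C)c3O2)=CC1=O | target

**Totals**
Total step count: 10. Longest linear sequence: 8 steps (steps 3 to 10 from 4, or steps 1, 2 and 5 to 10 from 1).

**Steps most likely to fail**

Step 8. The carbenoid may be intercepted by the lone pair of the benzylic ether oxygen (five-membered oxonium ylide, then benzyl shift to a benzofuranone), it may dimerise, or the catalyst may discriminate the two benzylic hydrogens poorly. The fallback closes ring C through O1–C2 instead of C2–C3. It sets out from acetophenone 6 and isovanillin 1. Claisen–Schmidt condensation (KOH, EtOH–H2O, rt) would give (E)-1-(2,6-dihydroxy-4-methoxy-3,5-dimethylphenyl)-3-(3-hydroxy-4-methoxyphenyl)prop-2-en-1-one F1. Intramolecular oxa-Michael addition (NaOAc, EtOH, reflux) would give racemic 5-hydroxy-2-(3-hydroxy-4-methoxyphenyl)-7-methoxy-6,8-dimethylchroman-4-one F2. Preparative HPLC on a chiral stationary phase would separate the (S)-enantiomer, which is 12, from (R)-5-hydroxy-2-(3-hydroxy-4-methoxyphenyl)-7-methoxy-6,8-dimethylchroman-4-one F3. F3 would be returned to the NaOAc equilibration (racemisation by way of F1) and resolved again. The route is rejoined at 12.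

Step 7. The twisted, di-ortho-substituted enolate may be trifluoroacetylated on oxygen instead of carbon, or the ring A silyl group may drift to the enolate oxygen, so that no 1,3-diketone is available for diazo transfer. The fallback avoids a free enolate and builds the diazo group by substitution. It sets out from 8. Soft enolisation (Me3SiOTf, Et3N, CH2Cl2, 0 °C) would give {1-[2-(3-(tert-butyldimethylsilyloxy)-4-methoxybenzyloxy)-4-methoxy-3,5-dimethyl-6-(triisopropylsilyloxy)phenyl]vinyloxy}trimethylsilane F4. NBS (THF, −78 °C) would convert it into 2-bromo-1-{2-[3-(tert-butyldimethylsilyloxy)-4-methoxybenzyloxy]-4-methoxy-3,5-dimethyl-6-(triisopropylsilyloxy)phenyl}ethan-1-one F5. N,N'-Ditosylhydrazine and DBU (THF, 0 °C) would then displace bromide and expel two sulfinate groups to give diazoketone 10, where the route is rejoined.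

Step 10. With both phenols free, hydrogen abstraction at the ring A phenol, ortho-quinone formation or further oxidation may erode the yield, and the quinone with its activated C2–H may degrade in the aqueous buffer. The fallback oxidises ring B before ring A is unmasked. It sets out from 11. One equivalent of Bu4NF/AcOH (THF, −40 °C) should remove the unhindered ring B silyl group first, since the triisopropylsilyl ether is flanked by a methyl group and the peri carbonyl, giving (S)-2-(3-hydroxy-4-methoxyphenyl)-7-methoxy-6,8-dimethyl-5-(triisopropylsilyloxy)chroman-4-one F6. Oxidation with (KSO3)2NO (KH2PO4, acetone–H2O) would give (S)-2-methoxy-5-[7-methoxy-6,8-dimethyl-4-oxo-5-(triisopropylsilyloxy)chroman-2-yl]cyclohexa-2,5-diene-1,4-dione F7. HF·pyridine (THF, 0 °C) would then free the ring A phenol under acidic conditions and give 13, where the route ends.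

**Further compounds**
F1 | step 8 | (E)-1-(2,6-dihydroxy-4-methoxy-3,5-dimethylphenyl)-3-(3-hydroxy-4-methoxyphenyl)prop-2-en-1-one | COc1ccc(/C=C/C(=O)c2c(O)c(C)c(OC)c(C)c2O)cc1O
F2 | step 8 | racemic 5-hydroxy-2-(3-hydroxy-4-methoxyphenyl)-7-methoxy-6,8-dimethylchroman-4-one | COc1ccc(cc1O)C2CC(=O)c3c(O)c(C)c(OC)c(C)c3O2
F3 | step 8 | (R)-5-hydroxy-2-(3-hydroxy-4-methoxyphenyl)-7-methoxy-6,8-dimethylchroman-4-one | COc1ccc(cc1O)[C@H]2CC(=O)c3c(O)c(C)c(OC)c(C)c3O2
F4 | step 7 | {1-[2-(3-(tert-butyldimethylsilyloxy)-4-methoxybenzyloxy)-4-methoxy-3,5-dimethyl-6-(triisopropylsilyloxy)phenyl]vinyloxy}trimethylsilane | C=C(O[Si](C)(C)C)c1c(O[Si](C(C)C)(C(C)C)C(C)C)c(C)c(OC)c(C)c1OCc1ccc(OC)c(O[Si](C)(C)C(C)(C)C)c1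
F5 | step 7 | 2-bromo-1-{2-[3-(tert-butyldimethylsilyloxy)-4-methoxybenzyloxy]-4-methoxy-3,5-dimethyl-6-(triisopropylsilyloxy)phenyl}ethan-1-one | BrCC(=O)c1c(O[Si](C(C)C)(C(C)C)C(C)C)c(C)c(OC)c(C)c1OCc1ccc(OC)c(O[Si](C)(C)C(C)(C)C)c1
F6 | step 10 | (S)-2-(3-hydroxy-4-methoxyphenyl)-7-methoxy-6,8-dimethyl-5-(triisopropylsilyloxy)chroman-4-one | COc1ccc(cc1O)[C@@H]2CC(=O)c3c(O[Si](C(C)C)(C(C)C)C(C)C)c(C)c(OC)c(C)c3O2
F7 | step 10 | (S)-2-methoxy-5-[7-methoxy-6,8-dimethyl-4-oxo-5-(triisopropylsilyloxy)chroman-2-yl]cyclohexa-2,5-diene-1,4-dione | COC1=CC(=O)C([C@@H]2CC(=O)c3c(O[Si](C(C)C)(C(C)C)C(C)C)c(C)c(OC)c(C)c3O2)=CC1=O
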